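**Plan**

- Retrosynthesis: the three phenol O–H bonds go back to O–SiMe3. In each oxyphenyl ring (C1' bears the propenoyl chain, C4' the oxygen) the ring bonds C3'–C4' and C5'–C6' are cut, giving a 5-substituted 2-pyrone and a two-carbon ketene acetal. The three pyrone C5–vinyl bonds and the three amide C–N bonds are cut last.
- Enabling feature: each benzene ring carries only oxygen at C4' and the alkenyl carbon at C1', with C2', C3', C5' and C6' as CH. Pyrone C3, C4, C5 (side chain) and C6 plus the two carbons of a ketene acetal give exactly this pattern once the O1–C2 bridge leaves as carbon dioxide.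
- Forward: spermidine is acryloylated at N1, N5 and N10. Three 5-bromo-2-pyrone units made from coumalic acid are joined to the acrylamide termini by Heck coupling. All three benzene rings then form in one operation, one from each pyrone, and methanolysis of the silyl ethers gives the target.
- Stereochemistry: there are no stereocentres. The three E alkenes arise from syn carbopalladation and syn β-hydride elimination in the Heck step and are preserved by excluding light from then on.

Key step: step 5

Remark: steps 2, 3 and 5 are threefold and each consumes three equivalents of the small partner per spermidine core; one equivalent stands on the Reactants line and the two further equivalents are entered among the reagents that add atoms. The three arms react independently in the key step; its bridged-lactone and cyclohexadiene intermediates are drawn with all arms at the same stage, and the bridged lactone is a diastereomer mixture whose stereocentres vanish on aromatisation.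

**Route**

Step 1
Reactants: 1 coumalic acid
Product: 2 5-bromo-2H-pyran-2-one
Conditions: N-bromosuccinimide (1.1 equiv), LiOAc (0.2 equiv), MeCN–H2O 9:1, rt
Reagents that add atoms: N-bromosuccinimide, O=C1CCC(=O)N1Br
Why: Hunsdiecker-type bromodecarboxylation, in which C5 is the nucleophilic β-carbon of the ring enol ether O1–C6=C5, so electrophilic bromine should add ipso to the carboxyl-bearing carbon and the oxocarbenium ion should collapse by loss of carbon dioxide, while about one equivalent of brominating agent holds back a second bromination at C3.

Step 2
Reactants: 3 spermidine; 4 acryloyl chloride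
Product: 5 N1,N5,N10-triacryloylspermidine
Conditions: 4 (3.3 equiv in total), NaOH (2 M aq), CH2Cl2, 0 °C, 2,6-di-tert-butyl-4-methylphenol (trace)
Reagents that add atoms: acryloyl chloride (second equivalent), C=CC(=O)Cl; acryloyl chloride (third equivalent), C=CC(=O)Cl
Why: threefold Schotten–Baumann N-acylation, in which aminolysis of one acid chloride molecule by each of the two primary amines and the one secondary amine at 0 °C should far outrun aza-Michael addition to the acrylamides already formed, and the radical inhibitor suppresses oligomerisation.

Step 3
Reactants: 5 N1,N5,N10-triacryloylspermidine; 2 5-bromo-2H-pyran-2-one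
Product: 6 N1,N5,N10-tris[(E)-3-(2-oxo-2H-pyran-5-yl)acryloyl]spermidine
Conditions: 2 (3.6 equiv in total), Pd(OAc)2 (10 mol %), n-Bu4NCl, NaHCO3, DMF, 70 °C, dark
Reagents that add atoms: 5-bromo-2H-pyran-2-one (second equivalent), BrC1=COC(=O)C=C1; 5-bromo-2H-pyran-2-one (third equivalent), BrC1=COC(=O)C=C1
Why: threefold Mizoroki–Heck reaction, one bromopyrone per acrylamide terminus, in which zerovalent palladium formed in situ inserts into the C5–Br bond of 2, syn carbopalladation of each terminal acrylamide and syn β-hydride elimination should give the E alkenes, and ligand-free phase-transfer conditions with hydrogencarbonate as base and no free amine present spare the pyrone rings.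

Step 4
Reactants: 7 trimethylsilyl acetate
Product: 9 1,1-bis(trimethylsilyloxy)ethene, via lithium enolate 8 (not isolated)
Conditions: LiN(i-Pr)2 (1.05 equiv), THF, −78 °C; Me3SiCl, −78 °C to rt; filtration, distillation
Reagents that add atoms: chlorotrimethylsilane, C[Si](C)(C)Cl
Why: deprotonation of the silyl ester at low temperature and O-silylation of the lithium enolate by the hard chlorosilane is the standard preparation of ketene silyl acetals, and the product should be isolable by distillation with exclusion of moisture.

Step 5
Reactants: 6 N1,N5,N10-tris[(E)-3-(2-oxo-2H-pyran-5-yl)acryloyl]spermidine; 9 1,1-bis(trimethylsilyloxy)ethene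
Product: 12 N1,N5,N10-tris[(E)-4-(trimethylsilyloxy)cinnamoyl]spermidine, via tris(bridged lactone) cycloadduct 10 (not isolated), via tris(cyclohexadiene) 11 (not isolated)
Conditions: 9 (10 equiv in total), anhydrous 1,4-dioxane–MeCN, sealed tube, 100 °C, Ar, dark; volatiles removed in vacuo
Reagents that add atoms: 1,1-bis(trimethylsilyloxy)ethene (second equivalent), C=C(O[Si](C)(C)C)O[Si](C)(C)C; 1,1-bis(trimethylsilyloxy)ethene (third equivalent), C=C(O[Si](C)(C)C)O[Si](C)(C)C
Why: Proposed new method: each pyrone C3=C4–C5=C6 unit should act as an electron-poor diene and one molecule of the ketene acetal as an electron-rich dienophile in an inverse-electron-demand Diels–Alder reaction; the closest known type is the conversion of 5-acceptor 2-pyrones such as alkyl coumalates into para-oxygenated benzoates with ketene acetals or enol ethers, extended here to a 5-(2-carbamoylvinyl)pyrone and to three sites in one molecule. Each of the three benzene rings closes by an intermolecular [4+2] cycloaddition that forms the C6–CH2 and C3–C(OSiMe3)2 bonds (bridged lactone 10), after which retro-[4+2] loss of carbon dioxide gives cyclohexadiene 11 and 1,2-elimination of trimethylsilanol across CH2–C(OSiMe3)2 aromatises it. The bridgehead stereocentres of 10 are transient, so no stereocontrol is needed, and the E alkenes are not involved. The step needs regioselectivity (oxygen para and not meta to the side chain) and chemoselectivity (ring diene over side-chain alkene): C6 carries the ring oxygen and is the δ-carbon of both the lactone carbonyl and the amide carbonyl, so it is the most electrophilic site and should take the nucleophilic CH2 terminus, leaving the acetal carbon to bond to C3, and only closure onto C3 leads to irreversible carbon dioxide loss and an arene. The excess of 9 should drive all three arms to completion, and any reversible N-silylation of the two secondary amides is undone in the next step.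

Step 6
Reactants: 12 N1,N5,N10-tris[(E)-4-(trimethylsilyloxy)cinnamoyl]spermidine
Product: 13 N1,N5,N10-tri-(E)-p-coumaroylspermidine
Conditions: K2CO3 (0.1 equiv), MeOH, 0 °C to rt, dark; AcOH
Reagents that add atoms: none
Why: base-catalysed methanolysis of aryl trimethylsilyl ethers, with phenoxide as a good leaving group from silicon, should proceed at or below room temperature without touching the amides or the E alkenes, and any N–Si bond left from step 5 is cleaved at the same time.

**Compound list**

1 | coumalic acid (2-oxo-2H-pyran-5-carboxylic acid) | O=C(O)C1=COC(=O)C=C1 | starting material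
2 | 5-bromo-2H-pyran-2-one | BrC1=COC(=O)C=C1 | intermediate
3 | spermidine | NCCCCNCCCN | starting material
4 | acryloyl chloride | C=CC(=O)Cl | starting material
5 | N1,N5,N10-triacryloylspermidine | C=CC(=O)NCCCCN(CCCNC(=O)C=C)C(=O)C=C | intermediate
6 | N1,N5,N10-tris[(E)-3-(2-oxo-2H-pyran-5-yl)acryloyl]spermidine | O=C(/C=C/C1=COC(=O)C=C1)NCCCCN(CCCNC(=O)/C=C/C1=COC(=O)C=C1)C(=O)/C=C/C1=COC(=O)C=C1 | intermediate
7 | trimethylsilyl acetate | CC(=O)O[Si](C)(C)C | starting material
8 | lithium enolate of trimethylsilyl acetate | [Li+].[O-]C(=C)O[Si](C)(C)C | intermediate
9 | 1,1-bis(trimethylsilyloxy)ethene | C=C(O[Si](C)(C)C)O[Si](C)(C)C | intermediate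
10 | N1,N5,N10-tris{(E)-3-[3-oxo-8,8-bis(trimethylsilyloxy)-2-oxabicyclo[2.2.2]oct-5-en-6-yl]acryloyl}spermidine (diastereomer mixture) | O=C(/C=C/C1=CC2C(=O)OC1CC2(O[Si](C)(C)C)O[Si](C)(C)C)NCCCCN(CCCNC(=O)/C=C/C1=CC2C(=O)OC1CC2(O[Si](C)(C)C)O[Si](C)(C)C)C(=O)/C=C/C1=CC2C(=O)OC1CC2(O[Si](C)(C)C)O[Si](C)(C)C | intermediate
11 | N1,N5,N10-tris{(E)-3-[4,4-bis(trimethylsilyloxy)cyclohexa-1,5-dien-1-yl]acryloyl}spermidine | O=C(/C=C/C1=CCC(O[Si](C)(C)C)(O[Si](C)(C)C)C=C1)NCCCCN(CCCNC(=O)/C=C/C1=CCC(O[Si](C)(C)C)(O[Si](C)(C)C)C=C1)C(=O)/C=C/C1=CCC(O[Si](C)(C)C)(O[Si](C)(C)C)C=C1 | intermediate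
12 | N1,N5,N10-tris[(E)-4-(trimethylsilyloxy)cinnamoyl]spermidine | C[Si](C)(C)Oc1ccc(/C=C/C(=O)NCCCCN(CCCNC(=O)/C=C/c2ccc(O[Si](C)(C)C)cc2)C(=O)/C=C/c2ccc(O[Si](C)(C)C)cc2)cc1 | intermediate
13 | N1,N5,N10-tri-(E)-p-coumaroylspermidine | O=C(/C=C/c1ccc(O)cc1)NCCCCN(CCCNC(=O)/C=C/c1ccc(O)cc1)C(=O)/C=C/c1ccc(O)cc1 | target

**Summary**

Total step count: 6. Longest linear sequence: 4 steps (1 → 2 → 6 → 12 → 13, or 3 → 5 → 6 → 12 → 13).

**Steps most likely to fail**

Step 5. The vinylogous amide acceptor makes the pyrone less electron-poor than a coumalate, so cycloaddition may be slow. Silyl transfer or conjugate addition of the acetal could then compete, and incomplete reaction would leave arms at different stages. The fallback uses known chemistry and gives up the pyrone-based ring construction. It sets out from 5: a threefold Heck reaction with 4-iodophenyl acetate (Pd(OAc)2, n-Bu4NCl, NaHCO3, DMF, 80 °C) should give N1,N5,N10-tris[(E)-4-acetoxycinnamoyl]spermidine F1. Methanolysis of the three acetates (K2CO3, MeOH, rt, dark) then returns to the route at 13.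

Step 3. Three couplings must all go to completion on one molecule. Base-induced opening of the pyrone at the temperature required, or radical oligomerisation of the tris-acrylamide, may intervene. The fallback sets out from 2: Stille coupling with tributyl(vinyl)stannane (Pd(PPh3)4, toluene, 80 °C) should give 5-ethenyl-2H-pyran-2-one F2. A threefold, base-free cross-metathesis of F2 with 5 (second-generation Hoveyda–Grubbs catalyst, CH2Cl2, 40 °C, loss of ethene) is expected to be E-selective and returns to the route at 6.

Step 2. Amine that is not yet acylated may add in aza-Michael fashion to acrylamide groups already present, and the tris-acrylamide may oligomerise on concentration. The fallback sets out from 3: acylation with three equivalents of 3-chloropropanoyl chloride (aq NaOH, CH2Cl2, 0 °C) should give N1,N5,N10-tris(3-chloropropanoyl)spermidine F3, which carries no Michael acceptor during the acylation. Threefold dehydrochlorination (Et3N, MeCN, 60 °C) then unmasks the acrylamides and returns to the route at 5.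

**Further compounds**

F1 | step 5 | N1,N5,N10-tris[(E)-4-acetoxycinnamoyl]spermidine | CC(=O)Oc1ccc(/C=C/C(=O)NCCCCN(CCCNC(=O)/C=C/c2ccc(OC(C)=O)cc2)C(=O)/C=C/c2ccc(OC(C)=O)cc2)cc1
F2 | step 3 | 5-ethenyl-2H-pyran-2-one | C=CC1=COC(=O)C=C1
F3 | step 2 | N1,N5,N10-tris(3-chloropropanoyl)spermidine | O=C(CCCl)NCCCCN(CCCNC(=O)CCCl)C(=O)CCCl
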